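A direct plan would formylate a methoxyresorcinol, build the pyran ring with an enal to give chromene aldehyde A1, and then hydrogenate the chromene to a chroman.
After MOM protection, an aldol condensation with a protected acetophenone would give chalcone A2; an oxidative 1,2-aryl shift with a trivalent thallium salt and an acid-mediated closure would lead to chroman isoflavone A3.
Acetylation, quinone dehydrogenation and deacetylation would then restore the chromene, for about eleven steps in all.
Weak point 1: saturating the chromene before the thallium step and re-oxidising it afterwards, with acetylation and deacetylation around it, would spend four operations that form no bond of the target.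
Weak point 2: the oxidative aryl shift would need a stoichiometric, highly toxic metal oxidant, would compete with aurone and flavone formation, and would release nitric acid onto two acid-labile MOM ethers.
Weak point 3: the pyran closure with the enal would have to choose between O2′ and O4′ of ring B with only a hydrogen bond to steer it, at the start of a long linear sequence.

**Retrosynthetic overview**
In ring B the C2′ hydroxyl is para to the C5′ methoxy group, and the aryl bond at C1′ is ortho to that hydroxyl; this is the pattern an SN2′-type substitution on a para-quinone monoketal leaves behind.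
The key disconnection is therefore C3–C1′ together with O1–C2: enaminone 2 (ring A plus C2, C3, C4) and quinone monoketal 8 (dearomatised ring B) are joined, ring B is re-aromatised and ring C is closed in one redox-neutral operation without protecting groups.
Ring order: ring C closes in the key step; ring D (the 2,2-dimethylpyran) closes last, by gold-catalysed hydroarylation of an aryl 1,1-dimethylpropargyl ether carried from isovanillin, whose hydroxyl, methoxy and formyl groups map onto O4′, the 5′-methoxy group and (after Baeyer–Villiger oxidation) O2′.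
The design needs no thallium and no chroman/chromene redox detour, because the alkene is made in the last step; the pyran oxygen is fixed as O4′ because the O–C(Me)2 bond is made on the only hydroxyl of isovanillin and never broken.

Key step: step 5

Remark on the chemistry: the target is achiral, so no stereocentre has to be set. Atom labels follow isoflavone numbering (O1 to C8a for rings A and C, C1′ to C6′ for ring B); the pyran is ring D.

**Step 1**
Reactants: 1 2,4-dihydroxyacetophenone
Product: 2 (E)-1-(2,4-dihydroxyphenyl)-3-(dimethylamino)prop-2-en-1-one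
Conditions: Me2NCH(OMe)2 (1.5 equiv), toluene, 80 °C
Reagents that add atoms: N,N-dimethylformamide dimethyl acetal COC(OC)N(C)C
Why: Enaminone formation by condensation of the methyl ketone with the amide acetal gives the hydrogen-bonded (E)-vinylogous amide, and the modest temperature and small excess of the acetal should keep O-methylation of the acidic 4-hydroxyl in check.

**Step 2**
Reactants: 3 isovanillin (3-hydroxy-4-methoxybenzaldehyde); 4 3-chloro-3-methylbut-1-yne
Product: 5 4-methoxy-3-[(2-methylbut-3-yn-2-yl)oxy]benzaldehyde
Conditions: K2CO3, KI (cat.), CuI (cat.), DMF, 65 °C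
Reagents that add atoms: none
Why: Copper-assisted O-propargylation of a phenol with a tertiary propargylic chloride is the standard way to aryl 1,1-dimethylpropargyl ethers, and isovanillin has only one hydroxyl, so the ether can form only on the oxygen that becomes O4′.

**Step 3**
Reactants: 5 4-methoxy-3-[(2-methylbut-3-yn-2-yl)oxy]benzaldehyde
Product: 7 4-methoxy-3-[(2-methylbut-3-yn-2-yl)oxy]phenol, via aryl formate 6 (not isolated)
Conditions: mCPBA, CH2Cl2, 0 °C → rt; then K2CO3 (cat.), MeOH, rt
Reagents that add atoms: 3-chloroperoxybenzoic acid O=C(OO)c1cccc(Cl)c1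
Why: In this Baeyer–Villiger (Dakin-type) oxidation the electron-rich 3,4-dialkoxyphenyl group migrates in preference to hydride to give formate 6, which catalytic carbonate in methanol cleaves to the phenol, while the terminal alkyne does not react with the peracid at this temperature.

**Step 4**
Reactants: 7 4-methoxy-3-[(2-methylbut-3-yn-2-yl)oxy]phenol
Product: 8 4,4-dimethoxy-3-[(2-methylbut-3-yn-2-yl)oxy]cyclohexa-2,5-dien-1-one
Conditions: PhI(OAc)2, MeOH, 0 °C; NaHCO3 (aq.) work-up
Reagents that add atoms: methanol CO
Why: Oxidative dearomatisation of a para-methoxyphenol with a hypervalent iodine reagent lets methanol trap the phenoxenium-type intermediate at the methoxy-bearing para carbon, giving a para-quinone monoketal that the 3-alkoxy group stabilises as a vinylogous ester, and the alkyne and the ether are inert to the oxidant.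

**Step 5**
Reactants: 2 (E)-1-(2,4-dihydroxyphenyl)-3-(dimethylamino)prop-2-en-1-one; 8 4,4-dimethoxy-3-[(2-methylbut-3-yn-2-yl)oxy]cyclohexa-2,5-dien-1-one
Product: 11 7-hydroxy-3-{2-hydroxy-5-methoxy-4-[(2-methylbut-3-yn-2-yl)oxy]phenyl}-4H-chromen-4-one, via cyclohexa-2,4-dienone adduct 9 (not isolated), via α-aryl enaminone 10 (not isolated)
Conditions: 2 (1.2 equiv), C6F5CO2H (1.2 equiv), (CF3)2CHOH–CH2Cl2, 4 Å MS, 0 °C → rt; then 50 °C
Reagents that add atoms: none
Why: Proposed new method: the acid in the strongly hydrogen-bond-donating fluoroalcohol should ionise one methoxy group of ketal 8 to an O-methylated quinone (oxocarbenium) ion, which the nucleophilic α-carbon of enaminone 2 attacks at C6 of 8 (the carbon next to the carbonyl group, the future C1′) in an SN2′-type substitution to give adduct 9; enolisation of the dienone then aromatises ring B, so that the former carbonyl oxygen becomes the 2′-hydroxyl and the remaining ketal oxygen the 5′-methoxy group (enaminone 10), and the ring A phenol adds to the β-carbon with loss of dimethylamine. The closest known reaction types are the acid-promoted coupling of quinone monoketals with arenes and alkenes in fluoroalcohols, which gives 2-substituted 4-methoxyphenols and 5-methoxy-2,3-dihydrobenzofurans, and the electrophile-triggered chromone annulation of ortho-hydroxyaryl enaminones; an enaminone has not been used as the π-nucleophile toward a quinone monoketal in this way. Ring C closes by a 6-endo-trig addition–elimination (O1 to C2), as in isoflavone syntheses from deoxybenzoin-derived enaminones, and no stereocentre persists because the sp3 carbon of 9 is flattened on aromatisation. The step needs attack at C6 and not at C2 or by conjugate addition at C5: C2 is the electron-rich α-carbon of the vinylogous ester and is screened by the tertiary ether, and a weak acid in the fluoroalcohol should favour ketal ionisation over carbonyl activation. It also needs closure through the ring A phenol and not through the new 2′-hydroxyl to a 3-aroylbenzofuran; the former gives the six-membered γ-pyrone and is the course that enaminones of 2,2′-dihydroxydeoxybenzoins are expected to take in isoflavone synthesis. The slight excess of 2 should outrun both its own acid-mediated closure to 7-hydroxychromone and arylation of the electron-rich product by remaining 8, and the stoichiometric acid ties up the dimethylamine that is released.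

**Step 6**
Reactants: 11 7-hydroxy-3-{2-hydroxy-5-methoxy-4-[(2-methylbut-3-yn-2-yl)oxy]phenyl}-4H-chromen-4-one
Product: 12 7-hydroxy-3-(5-hydroxy-8-methoxy-2,2-dimethyl-2H-chromen-6-yl)-4H-chromen-4-one
Conditions: Ph3PAuNTf2 (5 mol%), ClCH2CH2Cl–THF, rt → 40 °C
Reagents that add atoms: none
Why: In this gold-catalysed cycloisomerisation (6-endo-dig intramolecular hydroarylation) of an aryl 1,1-dimethylpropargyl ether, monovalent gold activates the alkyne, C3′ (the only free ortho position, since C5′ carries the methoxy group) attacks its terminal carbon and protodeauration releases the catalyst, so the O4′–C(Me)2 bond is never broken, the pyran cannot close on O2′, and the gem-dimethyl group favours the six-membered over the five-membered closure.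

**Compound list**
1 | 2,4-dihydroxyacetophenone | CC(=O)c1ccc(O)cc1O | starting material
2 | (E)-1-(2,4-dihydroxyphenyl)-3-(dimethylamino)prop-2-en-1-one | CN(C)/C=C/C(=O)c1ccc(O)cc1O | intermediate
3 | isovanillin (3-hydroxy-4-methoxybenzaldehyde) | COc1ccc(C=O)cc1O | starting material
4 | 3-chloro-3-methylbut-1-yne | CC(C)(Cl)C#C | starting material
5 | 4-methoxy-3-[(2-methylbut-3-yn-2-yl)oxy]benzaldehyde | COc1ccc(C=O)cc1OC(C)(C)C#C | intermediate
6 | 4-methoxy-3-[(2-methylbut-3-yn-2-yl)oxy]phenyl formate | COc1ccc(OC=O)cc1OC(C)(C)C#C | intermediate (not isolated)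
7 | 4-methoxy-3-[(2-methylbut-3-yn-2-yl)oxy]phenol | COc1ccc(O)cc1OC(C)(C)C#C | intermediate
8 | 4,4-dimethoxy-3-[(2-methylbut-3-yn-2-yl)oxy]cyclohexa-2,5-dien-1-one | COC1(OC)C=CC(=O)C=C1OC(C)(C)C#C | intermediate
9 | 6-[3-(dimethylamino)-1-(2,4-dihydroxyphenyl)-1-oxoprop-2-en-2-yl]-4-methoxy-3-[(2-methylbut-3-yn-2-yl)oxy]cyclohexa-2,4-dien-1-one (racemic, alkene geometry not fixed) | CN(C)C=C(C(=O)c1ccc(O)cc1O)C1C=C(OC)C(OC(C)(C)C#C)=CC1=O | intermediate (not isolated)
10 | 3-(dimethylamino)-1-(2,4-dihydroxyphenyl)-2-{2-hydroxy-5-methoxy-4-[(2-methylbut-3-yn-2-yl)oxy]phenyl}prop-2-en-1-one (alkene geometry not fixed) | CN(C)C=C(C(=O)c1ccc(O)cc1O)c1cc(OC)c(OC(C)(C)C#C)cc1O | intermediate (not isolated)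
11 | 7-hydroxy-3-{2-hydroxy-5-methoxy-4-[(2-methylbut-3-yn-2-yl)oxy]phenyl}-4H-chromen-4-one | COc1cc(-c2coc3cc(O)ccc3c2=O)c(O)cc1OC(C)(C)C#C | intermediate
12 | 7-hydroxy-3-(5-hydroxy-8-methoxy-2,2-dimethyl-2H-chromen-6-yl)-4H-chromen-4-one | COc1cc(-c2coc3cc(O)ccc3c2=O)c(O)c2c1OC(C)(C)C=C2 | target

**Step count and risks**
Total step count: 6. Longest linear sequence: 5 steps (3 → 5 → 7 → 8 → 11 → 12).

Steps most likely to fail:

1. Step 5 (proposed new method). The enaminone could add in conjugate fashion at C5 of 8, next to the ketal carbon, which would place ring C ortho to the methoxy group. The acid could also close 2 to 7-hydroxychromone before it meets the electrophile, or traces of water could hydrolyse the ketal to the quinone. The fallback uses known chemistry, a Suzuki–Miyaura coupling; it sets out from 2 and 7 and comes back at 11. Iodine in methanol would turn 2 into 7-hydroxy-3-iodo-4H-chromen-4-one F1 by iodocyclisation. N-Iodosuccinimide in MeCN would iodinate 7 para to the ether oxygen to give 2-iodo-4-methoxy-5-[(2-methylbut-3-yn-2-yl)oxy]phenol F2, and Ac2O/pyridine would give 2-iodo-4-methoxy-5-[(2-methylbut-3-yn-2-yl)oxy]phenyl acetate F3. Miyaura borylation (B2pin2, PdCl2(dppf), KOAc, dioxane, 80 °C) would give 4-methoxy-5-[(2-methylbut-3-yn-2-yl)oxy]-2-(4,4,5,5-tetramethyl-1,3,2-dioxaborolan-2-yl)phenyl acetate F4. Coupling of F4 with F1 (PdCl2(dppf), K3PO4, dioxane–H2O) would give 2-(7-hydroxy-4-oxo-4H-chromen-3-yl)-4-methoxy-5-[(2-methylbut-3-yn-2-yl)oxy]phenyl acetate F5, and K2CO3 in MeOH would remove the acetate to return to 11.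

2. Step 6. The free phenols and the pyrone carbonyl could bind and slow the cationic gold catalyst, adventitious water could hydrate the alkyne to a methyl ketone, or the five-membered (exo) closure could compete. The fallback sets out from 11 and comes back at 12, replacing π-acid catalysis with a pericyclic cascade. TBSCl/imidazole in DMF would give 7-[(tert-butyldimethylsilyl)oxy]-3-{2-[(tert-butyldimethylsilyl)oxy]-5-methoxy-4-[(2-methylbut-3-yn-2-yl)oxy]phenyl}-4H-chromen-4-one F6. Heating in N,N-diethylaniline at 180 °C would trigger the aryl propargyl ether Claisen rearrangement, 1,5-hydrogen shift and oxa-6π electrocyclisation to 7-[(tert-butyldimethylsilyl)oxy]-3-{5-[(tert-butyldimethylsilyl)oxy]-8-methoxy-2,2-dimethyl-2H-chromen-6-yl}-4H-chromen-4-one F7. With O2′ silylated, only the O4′ hydroxyl formed in the rearrangement can feed the hydrogen shift, so the pyran again closes on O4′. Bu4NF in THF would then give 12.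

3. Step 4. The acetic acid released by the oxidant could hydrolyse the ketal to the 2-alkoxy-1,4-benzoquinone during reaction or isolation, and over-oxidation of the electron-rich phenol could compete. The fallback sets out from 7 and comes back at 8, reaching the ketal from a base-stable bisketal. MeI/K2CO3 in acetone would give 1,4-dimethoxy-2-[(2-methylbut-3-yn-2-yl)oxy]benzene F8. Anodic oxidation (Pt anode, KOH, MeOH, 0 °C, undivided cell) would give 3,3,6,6-tetramethoxy-1-[(2-methylbut-3-yn-2-yl)oxy]cyclohexa-1,4-diene F9. Monohydrolysis in dilute aqueous AcOH–acetone at 0 °C should be regioselective: the ketal carbon conjugated with the ether oxygen through the ring alkene ionises first, which gives 8.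

**Further compounds**
F1 | step 5 | 7-hydroxy-3-iodo-4H-chromen-4-one | O=c1c(I)coc2cc(O)ccc12
F2 | step 5 | 2-iodo-4-methoxy-5-[(2-methylbut-3-yn-2-yl)oxy]phenol | COc1cc(I)c(O)cc1OC(C)(C)C#C
F3 | step 5 | 2-iodo-4-methoxy-5-[(2-methylbut-3-yn-2-yl)oxy]phenyl acetate | COc1cc(I)c(OC(C)=O)cc1OC(C)(C)C#C
F4 | step 5 | 4-methoxy-5-[(2-methylbut-3-yn-2-yl)oxy]-2-(4,4,5,5-tetramethyl-1,3,2-dioxaborolan-2-yl)phenyl acetate | COc1cc(B2OC(C)(C)C(C)(C)O2)c(OC(C)=O)cc1OC(C)(C)C#C
F5 | step 5 | 2-(7-hydroxy-4-oxo-4H-chromen-3-yl)-4-methoxy-5-[(2-methylbut-3-yn-2-yl)oxy]phenyl acetate | COc1cc(-c2coc3cc(O)ccc3c2=O)c(OC(C)=O)cc1OC(C)(C)C#C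
F6 | step 6 | 7-[(tert-butyldimethylsilyl)oxy]-3-{2-[(tert-butyldimethylsilyl)oxy]-5-methoxy-4-[(2-methylbut-3-yn-2-yl)oxy]phenyl}-4H-chromen-4-one | COc1cc(-c2coc3cc(O[Si](C)(C)C(C)(C)C)ccc3c2=O)c(O[Si](C)(C)C(C)(C)C)cc1OC(C)(C)C#C
F7 | step 6 | 7-[(tert-butyldimethylsilyl)oxy]-3-{5-[(tert-butyldimethylsilyl)oxy]-8-methoxy-2,2-dimethyl-2H-chromen-6-yl}-4H-chromen-4-one | COc1cc(-c2coc3cc(O[Si](C)(C)C(C)(C)C)ccc3c2=O)c(O[Si](C)(C)C(C)(C)C)c2c1OC(C)(C)C=C2
F8 | step 4 | 1,4-dimethoxy-2-[(2-methylbut-3-yn-2-yl)oxy]benzene | COc1ccc(OC)cc1OC(C)(C)C#C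
F9 | step 4 | 3,3,6,6-tetramethoxy-1-[(2-methylbut-3-yn-2-yl)oxy]cyclohexa-1,4-diene | COC1(OC)C=CC(OC)(OC)C=C1OC(C)(C)C#C
A1 | direct plan | 5-hydroxy-8-methoxy-2,2-dimethyl-2H-chromene-6-carbaldehyde | COc1cc(C=O)c(O)c2C=CC(C)(C)Oc12
A2 | direct plan | (E)-1-[2-hydroxy-4-(methoxymethoxy)phenyl]-3-[8-methoxy-5-(methoxymethoxy)-2,2-dimethylchroman-6-yl]prop-2-en-1-one | COCOc1ccc(C(=O)/C=C/c2cc(OC)c3OC(C)(C)CCc3c2OCOC)c(O)c1
A3 | direct plan | 7-hydroxy-3-(5-hydroxy-8-methoxy-2,2-dimethylchroman-6-yl)-4H-chromen-4-one | COc1cc(-c2coc3cc(O)ccc3c2=O)c(O)c2c1OC(C)(C)CC2
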